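**Retrosynthetic overview**

1. Lettering: ring A is the terminal 3,5-dihydroxyphenyl; rings B and E are the two 1,2,3-triaryloxy-5-hydroxybenzenes; ring C is the 2,6-dihydroxy-1,4-dioxybenzene between them; rings D (on B), F and H (on E) are the inner rings of the three biaryl units, each bonded to a 2,4,6-trihydroxyphenyl ring.
2. The strategy rests on rings D, F and H: each carries oxygen on C1 (the ether oxygen), C2, C4 and C6, hydrogen on C3 and the aryl group on C5, so all three come from one phenol, 2,2',4,4',6,6'-hexamethoxybiphenyl-3-ol, used three times.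
3. That ring is disconnected at C3–C4 to a 2-aryl-3-methoxy-4-(1-methoxyvinyl)-4-silyloxycyclobutenone (thermal opening to a dienylketene, then 6π closure). One stage back, C1–C2 comes from 1-methoxyvinyllithium and the biaryl bond C5–C1' from 2,4,6-trimethoxyphenyllithium, both added to dimethyl squarate carbonyls.
4. Rings E, C and B are bought as fluorobenzaldehydes and joined iteratively: a hindered phenol displaces fluoride (SNAr), then the formyl group is oxidised to the next hindered phenol (Baeyer–Villiger/Dakin); ring A is added by Ullmann coupling and all 24 methyl ethers are cleaved last.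
5. Ring formation: only the inner biaryl ring is constructed (step 4, one batch serving D, F and H); every other ring is purchased.

Key step: step 4

Assumption: 2,6-difluoro-4-methoxybenzaldehyde, 4-fluoro-2,6-dimethoxybenzaldehyde and 1-iodo-3,5-dimethoxybenzene are taken as purchasable; the target has no stereocentre and no stereogenic axis (each biaryl carries a symmetric 2,4,6-trioxygenated ring), so only constitution has to be controlled; ArO below stands for 2,2',4,4',6,6'-hexamethoxybiphenyl-3-yloxy.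

**Route**

Step 1
Reactants: 1 1,3,5-trimethoxybenzene; 2 dimethyl squarate
Product: 4 rac-4-hydroxy-2,3-dimethoxy-4-(2,4,6-trimethoxyphenyl)cyclobut-2-en-1-one, via 2,4,6-trimethoxyphenyllithium 3 (not isolated)
Conditions: n-BuLi, THF, 0 °C to rt; then 2, THF, −78 °C; aq. NH4Cl
Reagents that add atoms: none
Why: Directed ortho-lithiation between two methoxy groups gives 3, which should add 1,2 to one squarate carbonyl and stop at mono-addition at −78 °C; the crowded biaryl bond is thus made as a simple carbonyl addition.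

Step 2
Reactants: 4 rac-4-hydroxy-2,3-dimethoxy-4-(2,4,6-trimethoxyphenyl)cyclobut-2-en-1-one
Product: 5 3-methoxy-4-(2,4,6-trimethoxyphenyl)cyclobut-3-ene-1,2-dione
Conditions: conc. HCl (cat.), CH2Cl2, rt
Reagents that add atoms: water, O
Why: Acid-catalysed allylic transposition and hydrolysis (ionisation of the tertiary carbinol, capture of water at the methoxy-bearing terminus, loss of methanol) is the standard squarate route to 3-aryl-4-alkoxycyclobutenediones.

Step 3
Reactants: 5 3-methoxy-4-(2,4,6-trimethoxyphenyl)cyclobut-3-ene-1,2-dione; 6 methyl vinyl ether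
Product: 9 rac-4-(tert-butyldimethylsilyloxy)-3-methoxy-4-(1-methoxyvinyl)-2-(2,4,6-trimethoxyphenyl)cyclobut-2-en-1-one, via 1-methoxyvinyllithium 7 (not isolated), via lithium cyclobutenolate 8 (not isolated)
Conditions: 6, t-BuLi, THF, −78 to 0 °C; then 5, THF, −78 °C; then TBSOTf, −78 to −20 °C; aq. NaHCO3
Reagents that add atoms: tert-butyldimethylsilyl trifluoromethanesulfonate (TBSOTf), CC(C)(C)[Si](C)(C)OS(=O)(=O)C(F)(F)F
Why: α-Lithiation of the vinyl ether, then 1,2-addition to the ketone-like carbonyl of 5 (the one on the methoxy-bearing ring carbon; the other is a vinylogous ester screened by the di-ortho-methoxyaryl group) and in situ O-silylation, with tert-butyldimethylsilyl chosen so that the later aryl silyl ether survives base-mediated methylation; the new quaternary carbon is racemic and is erased in step 4.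

Step 4
Reactants: 9 rac-4-(tert-butyldimethylsilyloxy)-3-methoxy-4-(1-methoxyvinyl)-2-(2,4,6-trimethoxyphenyl)cyclobut-2-en-1-one
Product: 12 4-(tert-butyldimethylsilyloxy)-3,5-dimethoxy-2-(2,4,6-trimethoxyphenyl)phenol, via dienylketene 10 (not isolated), via cyclohexa-2,4-dienone 11 (not isolated)
Conditions: toluene, 110 °C, argon, 0.02 M
Reagents that add atoms: none
Why: Moore ring expansion: on heating, the cyclobutenone undergoes conrotatory 4π ring opening with cleavage of the C1–C4 bond, the donor silyloxy group rotating outward so that the 1-methoxyvinyl group ends up cis to the ketene in the (Z)-dienylketene 10. A thermal disrotatory 6π electrocyclisation then joins the ketene carbon to the vinyl CH2 terminus, which closes the six-membered carbocycle by forming the future C3–C4 bond of the inner biaryl ring and gives dienone 11; its enolisation to the aromatic phenol 12 makes the sequence irreversible. The closest known reaction type is the thermolysis of 4-alkenyl-4-oxycyclobutenones (1-alkoxyvinyl groups included) to mono-protected hydroquinones. No stereocentre is formed, and the racemic quaternary carbon of 9 becomes an sp2 ring carbon. The selectivity needed is constitutional (aryl group ortho to the new phenol, silyloxy group para to it): it is fixed by the carbonyl that the vinyllithium attacked in step 3, and the outward torquoselectivity of the oxygen substituent secures that the two termini can meet. The tetra-ortho-oxygenated biaryl bond is only a spectator, since it was made in step 1.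

Step 5
Reactants: 12 4-(tert-butyldimethylsilyloxy)-3,5-dimethoxy-2-(2,4,6-trimethoxyphenyl)phenol
Product: 13 3-(tert-butyldimethylsilyloxy)-2,2',4,4',6,6'-hexamethoxybiphenyl
Conditions: MeI, K2CO3, acetone, 50 °C
Reagents that add atoms: iodomethane, CI
Why: Williamson O-methylation of the only free phenol; the aryl silyl ether flanked by two methoxy groups should be stable to K2CO3 in dry acetone.

Step 6
Reactants: 13 3-(tert-butyldimethylsilyloxy)-2,2',4,4',6,6'-hexamethoxybiphenyl
Product: 14 2,2',4,4',6,6'-hexamethoxybiphenyl-3-ol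
Conditions: TBAF, AcOH, THF, 0 °C
Reagents that add atoms: none
Why: Fluoride-induced Si–O cleavage frees the hindered phenol (the future ether oxygen on C1 of rings D, F and H); acetic acid buffers the electron-rich phenoxide.

Step 7
Reactants: 14 2,2',4,4',6,6'-hexamethoxybiphenyl-3-ol; 15 2,6-difluoro-4-methoxybenzaldehyde
Product: 16 4-methoxy-2,6-bis(ArO)benzaldehyde
Conditions: 14 (2.3 equiv), Cs2CO3, DMSO, 110 °C, argon
Reagents that add atoms: none
Why: Twofold nucleophilic aromatic substitution (addition–elimination) of the two fluorides ortho to the formyl group builds ring E with both flanking ethers (to rings F and H) at once.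

Step 8
Reactants: 16 4-methoxy-2,6-bis(ArO)benzaldehyde
Product: 18 4-methoxy-2,6-bis(ArO)phenol, via aryl formate 17 (not isolated)
Conditions: mCPBA, CH2Cl2, 0 °C to rt; aq. Na2S2O3; then K2CO3 (cat.), MeOH, rt, argon
Reagents that add atoms: 3-chloroperoxybenzoic acid (mCPBA), OOC(=O)c1cccc(Cl)c1
Why: Baeyer–Villiger oxidation of the electron-rich benzaldehyde (aryl migration, Dakin-type) to the aryl formate and methanolysis should convert the SNAr-activating formyl group into the central hydroxyl of ring E.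

Step 9
Reactants: 18 4-methoxy-2,6-bis(ArO)phenol; 19 4-fluoro-2,6-dimethoxybenzaldehyde
Product: 20 4-[4-methoxy-2,6-bis(ArO)phenoxy]-2,6-dimethoxybenzaldehyde
Conditions: 19 (1.5 equiv), K2CO3, DMF, 120 °C, argon
Reagents that add atoms: none
Why: SNAr para to the formyl group; the hindered phenoxide attacks a ring carbon flanked only by hydrogens, and the two methoxy groups are meta to the leaving fluoride.

Step 10
Reactants: 20 4-[4-methoxy-2,6-bis(ArO)phenoxy]-2,6-dimethoxybenzaldehyde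
Product: 22 4-[4-methoxy-2,6-bis(ArO)phenoxy]-2,6-dimethoxyphenol, via aryl formate 21 (not isolated)
Conditions: mCPBA, CH2Cl2, 0 °C to rt; aq. Na2S2O3; then K2CO3 (cat.), MeOH, rt, argon
Reagents that add atoms: 3-chloroperoxybenzoic acid (mCPBA), OOC(=O)c1cccc(Cl)c1
Why: Baeyer–Villiger oxidation/methanolysis (Dakin-type) of a 2,4,6-trioxygenated benzaldehyde should give the ring C phenol whose hydroxyl lies between two methoxy groups.

Step 11
Reactants: 22 4-[4-methoxy-2,6-bis(ArO)phenoxy]-2,6-dimethoxyphenol; 15 2,6-difluoro-4-methoxybenzaldehyde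
Product: 23 2-fluoro-4-methoxy-6-{4-[4-methoxy-2,6-bis(ArO)phenoxy]-2,6-dimethoxyphenoxy}benzaldehyde
Conditions: 15 (3 equiv), K2CO3, DMF, 90 °C, argon
Reagents that add atoms: none
Why: SNAr at one ortho fluoride; the excess of 15 and the lower reactivity of the mono-ether should hold the reaction at mono-substitution.

Step 12
Reactants: 23 2-fluoro-4-methoxy-6-{4-[4-methoxy-2,6-bis(ArO)phenoxy]-2,6-dimethoxyphenoxy}benzaldehyde; 14 2,2',4,4',6,6'-hexamethoxybiphenyl-3-ol
Product: 24 4-methoxy-2-(ArO)-6-{4-[4-methoxy-2,6-bis(ArO)phenoxy]-2,6-dimethoxyphenoxy}benzaldehyde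
Conditions: 14 (2.5 equiv), Cs2CO3, DMSO, 120 °C, argon
Reagents that add atoms: none
Why: Second SNAr ortho to the formyl group, driven by an excess of the small phenoxide; fluoride is a far better SNAr leaving group than the aryloxide already in place, so ring B should receive its two different flanking ethers without exchange.

Step 13
Reactants: 24 4-methoxy-2-(ArO)-6-{4-[4-methoxy-2,6-bis(ArO)phenoxy]-2,6-dimethoxyphenoxy}benzaldehyde
Product: 26 4-methoxy-2-(ArO)-6-{4-[4-methoxy-2,6-bis(ArO)phenoxy]-2,6-dimethoxyphenoxy}phenol, via aryl formate 25 (not isolated)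
Conditions: mCPBA, CH2Cl2, 0 °C to rt; aq. Na2S2O3; then K2CO3 (cat.), MeOH, rt, argon
Reagents that add atoms: 3-chloroperoxybenzoic acid (mCPBA), OOC(=O)c1cccc(Cl)c1
Why: Baeyer–Villiger oxidation/methanolysis (Dakin-type) should convert the formyl group into the central hydroxyl of ring B.

Step 14
Reactants: 26 4-methoxy-2-(ArO)-6-{4-[4-methoxy-2,6-bis(ArO)phenoxy]-2,6-dimethoxyphenoxy}phenol; 27 1-iodo-3,5-dimethoxybenzene
Product: 28 tetracosa-O-methyl ether of the target
Conditions: 27 (3 equiv), CuI (20 mol %), picolinic acid (40 mol %), K3PO4, DMSO, 90 °C, argon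
Reagents that add atoms: none
Why: Ullmann-type copper-catalysed O-arylation with picolinic acid as ligand, a combination suited to di-ortho-substituted phenols, and an unhindered aryl iodide should attach ring A to the central oxygen of ring B.

Step 15
Reactants: 28 tetracosa-O-methyl ether of the target
Product: 29 CNP0294555.0 (target)
Conditions: BBr3 (excess), CH2Cl2, −78 °C to rt; then H2O; work-up under argon
Reagents that add atoms: none
Why: Lewis-acid ether cleavage: bromide attacks the O-methyl carbon of each boron-complexed aryl methyl ether, while diaryl ether and biaryl bonds offer no sp3 carbon and should stay intact.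

**Compound list**

1 | 1,3,5-trimethoxybenzene | COc1cc(OC)cc(OC)c1 | starting material
2 | dimethyl squarate (3,4-dimethoxycyclobut-3-ene-1,2-dione) | COC1=C(OC)C(=O)C1=O | starting material
3 | 2,4,6-trimethoxyphenyllithium | [Li]c1c(OC)cc(OC)cc1OC | intermediate (not isolated)
4 | rac-4-hydroxy-2,3-dimethoxy-4-(2,4,6-trimethoxyphenyl)cyclobut-2-en-1-one | COC1=C(OC)C(O)(c2c(OC)cc(OC)cc2OC)C1=O | intermediate
5 | 3-methoxy-4-(2,4,6-trimethoxyphenyl)cyclobut-3-ene-1,2-dione | COC1=C(c2c(OC)cc(OC)cc2OC)C(=O)C1=O | intermediate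
6 | methyl vinyl ether | C=COC | starting material
7 | 1-methoxyvinyllithium | [Li]C(=C)OC | intermediate (not isolated)
8 | lithium rac-2-methoxy-1-(1-methoxyvinyl)-4-oxo-3-(2,4,6-trimethoxyphenyl)cyclobut-2-en-1-olate | [Li+].[O-]C1(C(=C)OC)C(OC)=C(c2c(OC)cc(OC)cc2OC)C1=O | intermediate (not isolated)
9 | rac-4-(tert-butyldimethylsilyloxy)-3-methoxy-4-(1-methoxyvinyl)-2-(2,4,6-trimethoxyphenyl)cyclobut-2-en-1-one | O=C1C(c2c(OC)cc(OC)cc2OC)=C(OC)C1(O[Si](C)(C)C(C)(C)C)C(=C)OC | intermediate (key-step precursor)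
10 | (3Z)-4-(tert-butyldimethylsilyloxy)-3,5-dimethoxy-2-(2,4,6-trimethoxyphenyl)hexa-1,3,5-trien-1-one (dienylketene) | O=C=C(c1c(OC)cc(OC)cc1OC)/C(OC)=C(\C(=C)OC)O[Si](C)(C)C(C)(C)C | intermediate (not isolated)
11 | 4-(tert-butyldimethylsilyloxy)-3,5-dimethoxy-2-(2,4,6-trimethoxyphenyl)cyclohexa-2,4-dien-1-one | O=C1CC(OC)=C(O[Si](C)(C)C(C)(C)C)C(OC)=C1c1c(OC)cc(OC)cc1OC | intermediate (not isolated)
12 | 4-(tert-butyldimethylsilyloxy)-3,5-dimethoxy-2-(2,4,6-trimethoxyphenyl)phenol | Oc1cc(OC)c(O[Si](C)(C)C(C)(C)C)c(OC)c1-c1c(OC)cc(OC)cc1OC | intermediate (key-step product)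
13 | 3-(tert-butyldimethylsilyloxy)-2,2',4,4',6,6'-hexamethoxybiphenyl | COc1cc(OC)c(O[Si](C)(C)C(C)(C)C)c(OC)c1-c1c(OC)cc(OC)cc1OC | intermediate
14 | 2,2',4,4',6,6'-hexamethoxybiphenyl-3-ol | COc1cc(OC)c(O)c(OC)c1-c1c(OC)cc(OC)cc1OC | intermediate
15 | 2,6-difluoro-4-methoxybenzaldehyde | COc1cc(F)c(C=O)c(F)c1 | starting material
16 | 4-methoxy-2,6-bis(ArO)benzaldehyde | O=Cc1c(Oc2c(OC)cc(OC)c(-c3c(OC)cc(OC)cc3OC)c2OC)cc(OC)cc1Oc1c(OC)cc(OC)c(-c2c(OC)cc(OC)cc2OC)c1OC | intermediate
17 | 4-methoxy-2,6-bis(ArO)phenyl formate | O=COc1c(Oc2c(OC)cc(OC)c(-c3c(OC)cc(OC)cc3OC)c2OC)cc(OC)cc1Oc1c(OC)cc(OC)c(-c2c(OC)cc(OC)cc2OC)c1OC | intermediate (not isolated)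
18 | 4-methoxy-2,6-bis(ArO)phenol | Oc1c(Oc2c(OC)cc(OC)c(-c3c(OC)cc(OC)cc3OC)c2OC)cc(OC)cc1Oc1c(OC)cc(OC)c(-c2c(OC)cc(OC)cc2OC)c1OC | intermediate
19 | 4-fluoro-2,6-dimethoxybenzaldehyde | O=Cc1c(OC)cc(F)cc1OC | starting material
20 | 4-[4-methoxy-2,6-bis(ArO)phenoxy]-2,6-dimethoxybenzaldehyde | O=Cc1c(OC)cc(Oc2c(Oc3c(OC)cc(OC)c(-c4c(OC)cc(OC)cc4OC)c3OC)cc(OC)cc2Oc2c(OC)cc(OC)c(-c3c(OC)cc(OC)cc3OC)c2OC)cc1OC | intermediate
21 | 4-[4-methoxy-2,6-bis(ArO)phenoxy]-2,6-dimethoxyphenyl formate | O=COc1c(OC)cc(Oc2c(Oc3c(OC)cc(OC)c(-c4c(OC)cc(OC)cc4OC)c3OC)cc(OC)cc2Oc2c(OC)cc(OC)c(-c3c(OC)cc(OC)cc3OC)c2OC)cc1OC | intermediate (not isolated)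
22 | 4-[4-methoxy-2,6-bis(ArO)phenoxy]-2,6-dimethoxyphenol | Oc1c(OC)cc(Oc2c(Oc3c(OC)cc(OC)c(-c4c(OC)cc(OC)cc4OC)c3OC)cc(OC)cc2Oc2c(OC)cc(OC)c(-c3c(OC)cc(OC)cc3OC)c2OC)cc1OC | intermediate
23 | 2-fluoro-4-methoxy-6-{4-[4-methoxy-2,6-bis(ArO)phenoxy]-2,6-dimethoxyphenoxy}benzaldehyde | O=Cc1c(F)cc(OC)cc1Oc1c(OC)cc(Oc2c(Oc3c(OC)cc(OC)c(-c4c(OC)cc(OC)cc4OC)c3OC)cc(OC)cc2Oc2c(OC)cc(OC)c(-c3c(OC)cc(OC)cc3OC)c2OC)cc1OC | intermediate
24 | 4-methoxy-2-(ArO)-6-{4-[4-methoxy-2,6-bis(ArO)phenoxy]-2,6-dimethoxyphenoxy}benzaldehyde | O=Cc1c(Oc2c(OC)cc(OC)c(-c3c(OC)cc(OC)cc3OC)c2OC)cc(OC)cc1Oc1c(OC)cc(Oc2c(Oc3c(OC)cc(OC)c(-c4c(OC)cc(OC)cc4OC)c3OC)cc(OC)cc2Oc2c(OC)cc(OC)c(-c3c(OC)cc(OC)cc3OC)c2OC)cc1OC | intermediate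
25 | 4-methoxy-2-(ArO)-6-{4-[4-methoxy-2,6-bis(ArO)phenoxy]-2,6-dimethoxyphenoxy}phenyl formate | O=COc1c(Oc2c(OC)cc(OC)c(-c3c(OC)cc(OC)cc3OC)c2OC)cc(OC)cc1Oc1c(OC)cc(Oc2c(Oc3c(OC)cc(OC)c(-c4c(OC)cc(OC)cc4OC)c3OC)cc(OC)cc2Oc2c(OC)cc(OC)c(-c3c(OC)cc(OC)cc3OC)c2OC)cc1OC | intermediate (not isolated)
26 | 4-methoxy-2-(ArO)-6-{4-[4-methoxy-2,6-bis(ArO)phenoxy]-2,6-dimethoxyphenoxy}phenol | Oc1c(Oc2c(OC)cc(OC)c(-c3c(OC)cc(OC)cc3OC)c2OC)cc(OC)cc1Oc1c(OC)cc(Oc2c(Oc3c(OC)cc(OC)c(-c4c(OC)cc(OC)cc4OC)c3OC)cc(OC)cc2Oc2c(OC)cc(OC)c(-c3c(OC)cc(OC)cc3OC)c2OC)cc1OC | intermediate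
27 | 1-iodo-3,5-dimethoxybenzene | COc1cc(I)cc(OC)c1 | starting material
28 | tetracosa-O-methyl ether of the target (26 with its free hydroxyl carrying a 3,5-dimethoxyphenyl group) | COc1cc(OC)cc(Oc2c(Oc3c(OC)cc(OC)c(-c4c(OC)cc(OC)cc4OC)c3OC)cc(OC)cc2Oc2c(OC)cc(Oc3c(Oc4c(OC)cc(OC)c(-c5c(OC)cc(OC)cc5OC)c4OC)cc(OC)cc3Oc3c(OC)cc(OC)c(-c4c(OC)cc(OC)cc4OC)c3OC)cc2OC)c1 | intermediate
29 | CNP0294555.0 (all 24 hydroxyls free) | Oc1cc(O)cc(Oc2c(Oc3c(O)cc(Oc4c(Oc5c(O)cc(O)c(-c6c(O)cc(O)cc6O)c5O)cc(O)cc4Oc4c(O)cc(O)c(-c5c(O)cc(O)cc5O)c4O)cc3O)cc(O)cc2Oc2c(O)cc(O)c(-c3c(O)cc(O)cc3O)c2O)c1 | target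

**Step count and risks**

Total steps: 15. Longest linear sequence: 15 steps (1 to 29; phenol 14 from the same line is drawn on again in steps 7 and 12).

Most likely to fail, in this order:

Step 14. The phenoxide oxygen of 26 lies between two 2,6-dimethoxyaryloxy groups, so ligand exchange at copper and the C–O bond-forming event may be slow. The coupling may then stall while the aryl iodide is reduced and the electron-rich phenoxide is degraded oxidatively at 90 °C. The fallback sets out from 26 and comes back at 28, and replaces metal catalysis by SNAr plus removal of the activating group. Compound 26 with 19 (K2CO3, DMF, 120 °C, the reaction already relied on for the equally hindered 18 in step 9) should give 4-aryloxy-2,6-dimethoxybenzaldehyde F4. Rhodium-catalysed decarbonylation of the Tsuji–Wilkinson type (RhCl3·3H2O, 1,3-bis(diphenylphosphino)propane, diglyme, reflux) would then expel the formyl carbon as CO and leave the 3,5-dimethoxyphenyl ether 28.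

Step 12. The remaining fluoride of 23 is less activated than those of 15 and sits on a ring that already carries a very large aryloxy group, so the substitution may stall. At the temperature needed, the aryloxy group already in place may itself be displaced by the incoming phenoxide (ipso substitution with aryloxide leaving), which would scramble the two flanking groups of ring B. The fallback sets out from 22 and 14, comes back at 26, and replaces steps 11 to 13 by addition–elimination on a haloquinone at or below room temperature. Phenol 14 is added slowly to excess 2,6-dichloro-1,4-benzoquinone (O=C1C=C(Cl)C(=O)C(Cl)=C1; Cs2CO3, MeCN, 0 °C) to give 2-chloro-6-aryloxy-1,4-benzoquinone F1. Neither 14 nor 22 has a free ortho or para ring carbon, so only O-attack is open to them. F1 and 22 (Cs2CO3, MeCN, rt) should give the unsymmetrical 2,6-bis(aryloxy)quinone F2, and Na2S2O4 (THF/H2O) reduces it to hydroquinone F3. One equivalent of MeI with K2CO3 (DMF, 0 °C) is expected to methylate the hydroxyl meta to both aryloxy groups, which is the more acidic and the unhindered one, and this gives 26.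

Step 15. Twenty-four ether cleavages are asked of one operation. Cleavage may stop at partly methylated stages that are hard to separate from the product, and the free polyphenol may be lost to air oxidation during isolation. The fallback sets out from 28 and comes back at 29, and changes both the cleavage mode and the way the product is secured. Cleavage uses a hard Lewis acid with a soft nucleophile (AlCl3, EtSH, CH2Cl2, 0 °C to rt). The crude polyphenol is not purified but peracetylated (Ac2O, pyridine) to the tetracosaacetate F5, which is stable and can be chromatographed on silica, and under-cleaved fractions are returned to the cleavage. Acid-catalysed methanolysis of F5 (HCl, MeOH, argon) then releases 29.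

**Further compounds**

F1 | step 12 | 2-chloro-6-(2,2',4,4',6,6'-hexamethoxybiphenyl-3-yloxy)-1,4-benzoquinone | O=C1C=C(Cl)C(=O)C(Oc2c(OC)cc(OC)c(-c3c(OC)cc(OC)cc3OC)c2OC)=C1
F2 | step 12 | 2-(ArO)-6-{4-[4-methoxy-2,6-bis(ArO)phenoxy]-2,6-dimethoxyphenoxy}-1,4-benzoquinone | O=C1C=C(Oc2c(OC)cc(Oc3c(Oc4c(OC)cc(OC)c(-c5c(OC)cc(OC)cc5OC)c4OC)cc(OC)cc3Oc3c(OC)cc(OC)c(-c4c(OC)cc(OC)cc4OC)c3OC)cc2OC)C(=O)C(Oc2c(OC)cc(OC)c(-c3c(OC)cc(OC)cc3OC)c2OC)=C1
F3 | step 12 | 2-(ArO)-6-{4-[4-methoxy-2,6-bis(ArO)phenoxy]-2,6-dimethoxyphenoxy}benzene-1,4-diol | Oc1cc(Oc2c(OC)cc(Oc3c(Oc4c(OC)cc(OC)c(-c5c(OC)cc(OC)cc5OC)c4OC)cc(OC)cc3Oc3c(OC)cc(OC)c(-c4c(OC)cc(OC)cc4OC)c3OC)cc2OC)c(O)c(Oc2c(OC)cc(OC)c(-c3c(OC)cc(OC)cc3OC)c2OC)c1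
F4 | step 14 | 2,6-dimethoxy-4-[4-methoxy-2-(ArO)-6-{4-[4-methoxy-2,6-bis(ArO)phenoxy]-2,6-dimethoxyphenoxy}phenoxy]benzaldehyde | O=Cc1c(OC)cc(Oc2c(Oc3c(OC)cc(OC)c(-c4c(OC)cc(OC)cc4OC)c3OC)cc(OC)cc2Oc2c(OC)cc(Oc3c(Oc4c(OC)cc(OC)c(-c5c(OC)cc(OC)cc5OC)c4OC)cc(OC)cc3Oc3c(OC)cc(OC)c(-c4c(OC)cc(OC)cc4OC)c3OC)cc2OC)cc1OC
F5 | step 15 | tetracosa-O-acetate of the target | CC(=O)Oc1cc(OC(C)=O)cc(Oc2c(Oc3c(OC(C)=O)cc(Oc4c(Oc5c(OC(C)=O)cc(OC(C)=O)c(-c6c(OC(C)=O)cc(OC(C)=O)cc6OC(C)=O)c5OC(C)=O)cc(OC(C)=O)cc4Oc4c(OC(C)=O)cc(OC(C)=O)c(-c5c(OC(C)=O)cc(OC(C)=O)cc5OC(C)=O)c4OC(C)=O)cc3OC(C)=O)cc(OC(C)=O)cc2Oc2c(OC(C)=O)cc(OC(C)=O)c(-c3c(OC(C)=O)cc(OC(C)=O)cc3OC(C)=O)c2OC(C)=O)c1
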